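## Analysis of the target

Numbering used throughout:
- Ring A is the 3,4,5-trimethoxyphenyl ring (C1 to C6). C7 is the ketone carbon, C8 the stereocentre and C9 the methyl group.
- Ring B is C1' to C6'. It is bound through O4' on C4', carries methoxy groups on C3' and C5', and bears the chain C7'=C8'–C9'H2OH on C1'.

The target 10 is an open-chain 8-O-4' oxyneolignan. Ring A carries the C7 ketone; C8 bears H, C9 and O4'; and O4' sits on C4' of ring B between two methoxy groups, para to the (E)-allylic alcohol chain. Both rings have substitution patterns that can be bought, so no ring has to be built and all difficulty lies in the triad C7(=O)–C8–O4'. C8 is the only stereocentre, and with O4' > C7 > C9 > H the descriptor in the SMILES string translates into (R).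

C8–H is flanked by the aroyl group and the aryloxy group. Carbonates, alkoxides, basic fluoride or amine/Lewis acid pairs can therefore enolise it, and enolisation erases the only stereochemical information of the molecule. O4' belongs to a di-ortho-substituted phenol, so substitution at the secondary C8 calls for exactly the basic, forcing conditions that the product cannot stand.

The electron-rich cinnamyl alcohol has four weaknesses:
- it ionises in acid;
- it oxidises easily;
- it loses its (E) geometry under triplet sensitisation;
- it becomes a π-allyl precursor once acylated.

The C7 ketone in turn forbids late hydride or organometallic steps.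

The feature that the strategy uses is the C7–C8 bond. C7 is an acyl carbon and C8 carries the lone-pair donor O4', so C8 is as good a planar, stabilised radical as it is a labile carbanion. The bond can thus be made from an acyl metal species and a stereochemically blank C8.

## Retrosynthetic reasoning

**10 to 9 (O–Si bond at C9').** The only operation allowed after C8 is set is removal of a silyl group from the allylic oxygen. The forward step has to be free of base, so a buffered acidic fluoride source is planned. The silyl ether is needed because an acid chloride is present in the key step, and because an allylic ester or carbonate would be ionised by low-valent nickel.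

**9 to 7 + 8 (C7–C8 bond, key disconnection).**
- Where the cut falls: the central C–C bond is cut, not the C8–O4' bond that is usually cut. This divides the skeleton into the commercial C10 acyl unit 8 and the ring B unit 7.
- What is gained: C8 becomes a planar α-aryloxy radical in the forward sense, so the precursor 7 needs no configuration at all and can be racemic.
- What the forward reaction must achieve: join the two halves, funnel both enantiomers of 7 into (R)-9 under control of a chiral NiBr2(diglyme)/bis(oxazoline) catalyst, and do so without any base that could enolise the product.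
- Choice of reductant: a metal reductant is preferred to a photocatalyst, because triplet energy transfer would scramble the C7'=C8' geometry.

**7 to 5 + 6 (acyl–O bond of the redox-active ester).** A routine activation turns the carboxyl group of 5 into a one-electron leaving group.

**5 to 4 (ester C–O bond).** This is a saponification. It is harmless because C8 is still racemic.

**4 to 1 + 2 by way of 3 (C8–O4' and O–Si bonds).**
- Since configuration does not matter here, the hindered phenoxide of 1 can be alkylated with racemic 2 under ordinary basic conditions.
- The carboxyl carbon of 2 works twice. It first activates C8–Br for substitution by the hindered O4', and it later leaves in the decarboxylative key step.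
- Alkylating the phenol before silylation removes any need to differentiate the two hydroxy groups of 1.

## Alternatives that were turned down

Alternative 1: the textbook cut of C8–O4' in the ketone itself.
- Forward key step: a Williamson substitution of 2-bromo-1-(3,4,5-trimethoxyphenyl)propan-1-one A1 by the phenoxide of 1.
- Why turned down: A1 is racemic and configurationally unstable through halide exchange and enolisation. The product also sits in the presence of carbonate and phenoxide, so the route is short but can only give the racemate, and a resolution would discard half of the material.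
- Catalytic asymmetric version of the same bond: O–H insertion of the carbene from 2-diazo-1-(3,4,5-trimethoxyphenyl)propan-1-one A2 with CuOTf/bis(oxazoline). It has to outrun the 1,2-hydride shift from C9. It also sets C8 in a proton transfer on a free enol or ylide, next to a very hindered phenol.
- Chiral-pool version from a lactate sulfonate: this carries the labile centre through several further steps, including an organomagnesium addition. It is kept only as the fallback for step 4.

Alternative 2: cut of O4'–C4' (aryl ether bond from the ring B side).
- Forward key step: (R)-2-hydroxy-1-(3,4,5-trimethoxyphenyl)propan-1-one A3 would come from an enzymatic cross-acyloin condensation of the ring A aldehyde with a two-carbon aldehyde. It would be O-arylated with retention, either by nucleophilic aromatic substitution on a ring B aryl fluoride with a para formyl group or by a Cu(OAc)2-mediated Chan–Lam coupling. The product is (R)-3,5-dimethoxy-4-{[1-oxo-1-(3,4,5-trimethoxyphenyl)propan-2-yl]oxy}benzaldehyde A4.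
- Why turned down, electrophile: C4' is flanked by two π-donating methoxy groups that shield it and lower its electrophilicity.
- Why turned down, nucleophile: the nucleophile is a secondary alkoxide next to a ketone. It equilibrates through the enediolate, with loss of configuration and transposition of the carbonyl group.
- Why turned down, coupling partners: di-ortho-substituted arylboron reagents protodeboronate readily and couple poorly with secondary alcohols.
- Why turned down, step economy: A4 would still need a two-carbon homologation and an aldehyde-selective reduction beside the C7 ketone, all on a labile compound.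

Alternative 3: no skeletal cut, but stereochemical editing of the racemate at C8–H and C7=O by dynamic kinetic resolution.
- Forward key step: the racemic silyl-protected ketone A5 would be made from A1. It would be reduced with RuCl(p-cymene)(TsDPEN) in HCO2H/Et3N while C8 epimerises, to give the (1S,2R)-alcohol A6, which would be reoxidised to 9.
- Why turned down, economy: a second stereocentre (C7) is made only to be destroyed, at the price of two redox steps on top of the textbook assembly.
- Why turned down, rates: an acyclic α-aryloxy ketone has no second activating group. Its epimerisation in the buffered medium may therefore not outrun reduction.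
- Why turned down, reoxidation: the benzylic alcohol must be oxidised beside an electron-rich cinnamyl ether, and with amine-based oxidations this puts C8 at risk a second time.

Key step: step 4

Assumption 1: the absolute sense of induction in step 4 cannot be derived with certainty by analogy. Of the two commercial ligand antipodes, the one that furnishes (R)-9 is used. A first run, correlated with 9 from the lactate fallback, shows which one that is.

Assumption 2: (E)-sinapyl alcohol 1 is taken as commercially available. The fallback for step 1 gives access from syringaldehyde.

## Steps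

Step 1
Reactants: 1 (E)-sinapyl alcohol, 4-[(E)-3-hydroxyprop-1-en-1-yl]-2,6-dimethoxyphenol; 2 methyl 2-bromopropanoate (racemic)
Product: 4 methyl (±)-2-{4-[(E)-3-(tert-butyldimethylsilyloxy)prop-1-en-1-yl]-2,6-dimethoxyphenoxy}propanoate, via hydroxy ester 3 (not isolated)
Conditions: K2CO3 (3 equiv), DMF, N2, 23 to 40 °C; then imidazole, TBSCl, 23 °C
Reagents that add atoms: tert-butyldimethylsilyl chloride, CC(C)(C)[Si](C)(C)Cl
Why: Williamson ether synthesis followed by silylation in the same DMF solution; K2CO3 deprotonates only the phenol of 1, and the carbonyl-activated secondary bromide 2 accepts even the di-ortho-substituted phenoxide in an SN2 reaction. C8 is formed racemic on purpose, so base and warming cost nothing, and alkylation before silylation avoids any differentiation of the two hydroxy groups.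

Step 2
Reactants: 4 methyl (±)-2-{4-[(E)-3-(tert-butyldimethylsilyloxy)prop-1-en-1-yl]-2,6-dimethoxyphenoxy}propanoate
Product: 5 (±)-2-{4-[(E)-3-(tert-butyldimethylsilyloxy)prop-1-en-1-yl]-2,6-dimethoxyphenoxy}propanoic acid
Conditions: LiOH·H2O, THF/MeOH/H2O, 0 to 23 °C; then 0.5 M HCl to pH 4, 0 °C
Reagents that add atoms: lithium hydroxide, [Li+].[OH-]
Why: Saponification of a methyl ester; the primary silyl ether and the alkene are stable to LiOH, and the short cold acidification to pH 4 is too mild to cleave the silyl ether or to ionise the allylic C–O bond. C8 is still racemic, so enolisation is of no consequence.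

Step 3
Reactants: 5 (±)-2-{4-[(E)-3-(tert-butyldimethylsilyloxy)prop-1-en-1-yl]-2,6-dimethoxyphenoxy}propanoic acid; 6 N-hydroxyphthalimide
Product: 7 1,3-dioxoisoindolin-2-yl (±)-2-{4-[(E)-3-(tert-butyldimethylsilyloxy)prop-1-en-1-yl]-2,6-dimethoxyphenoxy}propanoate (redox-active ester)
Conditions: N,N'-diisopropylcarbodiimide, DMAP (10 mol %), CH2Cl2, 0 to 23 °C
Reagents that add atoms: none
Why: Steglich-type carbodiimide esterification; the acidic N–OH group of 6 intercepts the O-acylisourea quickly. Esters of this kind from 2-aryloxyalkanoic acids are stable enough for a short silica filtration or crystallisation, which gives clean material for the asymmetric step.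

Step 4
Reactants: 7 1,3-dioxoisoindolin-2-yl (±)-2-{4-[(E)-3-(tert-butyldimethylsilyloxy)prop-1-en-1-yl]-2,6-dimethoxyphenoxy}propanoate; 8 3,4,5-trimethoxybenzoyl chloride
Product: 9 (R)-2-{4-[(E)-3-(tert-butyldimethylsilyloxy)prop-1-en-1-yl]-2,6-dimethoxyphenoxy}-1-(3,4,5-trimethoxyphenyl)propan-1-one
Conditions: NiBr2(diglyme) (10 mol %), Ph-BOX = 2,2'-(propane-2,2-diyl)bis(4-phenyl-4,5-dihydro-1,3-oxazole) (12 mol %, enantiomer selected for the (R) ketone), Zn powder (2 equiv), 2,6-dimethylbenzoic acid (1 equiv), 3 Å MS, THF/DMA 7:3, 0 °C
Reagents that add atoms: none
Why: Proposed new method: the closest known reaction types are the NiCl2(dme)/bis(oxazoline)-catalysed asymmetric reductive acyl cross-coupling of acid chlorides with racemic secondary benzylic chlorides, the enantioconvergent nickel/bis(oxazoline) coupling of racemic benzylic N-hydroxyphthalimide esters with alkenyl bromides, and the racemic nickel/zinc ketone synthesis from such esters and acyl chlorides, and the new element is their merger on an α-aryloxyalkyl radical. Zerovalent nickel inserts into the C–Cl bond of 8 to give an aroyl complex of divalent nickel, while one-electron reduction of 7 by monovalent nickel or zinc breaks the N–O bond and the carboxyl radical loses CO2 at once, which leaves a planar radical at C8 that the lone pair of O4' stabilises. Both enantiomers of 7 give this one radical, which the aroyl complex traps reversibly, and reductive elimination from trivalent nickel forms C7–C8 and returns monovalent nickel. C8 is the only new stereocentre and is controlled by the C2-symmetric ligand in the reductive elimination, which has to tell the small C9 methyl group from ring B, a rigid wall because the methoxy groups on C3' and C5' twist it out of the C8–O4' plane, a size gap at least as large as methyl against aryl in the benzylic precedents. No ring is closed. Cross-coupling is favoured over the two homocouplings because 8 is activated by two-electron insertion and 7 by one-electron reduction. The C7'=C8' alkene is 1,2-disubstituted and electron-rich and so a slow acceptor for the nucleophilic C8 radical compared with capture by nickel, and a silyl ether at C9', unlike an ester or carbonate, is not ionised by zerovalent nickel. The strongest base present is phthalimide anion, which the carboxylic acid additive protonates, so C8–H of 9 should not exchange, just as the comparably acidic α-aryl ketones of the benzylic precedents keep their configuration in such a medium.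

Step 5
Reactants: 9 (R)-2-{4-[(E)-3-(tert-butyldimethylsilyloxy)prop-1-en-1-yl]-2,6-dimethoxyphenoxy}-1-(3,4,5-trimethoxyphenyl)propan-1-one
Product: 10 (R)-2-{4-[(E)-3-hydroxyprop-1-en-1-yl]-2,6-dimethoxyphenoxy}-1-(3,4,5-trimethoxyphenyl)propan-1-one (target, CNP0171423.1)
Conditions: HF·pyridine, pyridine, THF, 0 to 23 °C, polyethylene vessel; then pH 7 phosphate buffer
Reagents that add atoms: none
Why: Fluoride-mediated desilylation of a primary silyl ether in a weakly acidic buffer; unlike with Bu4NF, no species basic enough to enolise C7/C8 is present, and the medium is not acidic enough to ionise the electron-rich cinnamyl alcohol. C8 and the (E)-alkene are not touched.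

## Compound list

1 | (E)-sinapyl alcohol | COc1cc(/C=C/CO)cc(OC)c1O | starting material
2 | methyl 2-bromopropanoate (racemic) | COC(=O)C(C)Br | starting material
3 | methyl (±)-2-{4-[(E)-3-hydroxyprop-1-en-1-yl]-2,6-dimethoxyphenoxy}propanoate | COC(=O)C(C)Oc1c(OC)cc(/C=C/CO)cc1OC | intermediate (not isolated)
4 | methyl (±)-2-{4-[(E)-3-(tert-butyldimethylsilyloxy)prop-1-en-1-yl]-2,6-dimethoxyphenoxy}propanoate | COC(=O)C(C)Oc1c(OC)cc(/C=C/CO[Si](C)(C)C(C)(C)C)cc1OC | intermediate
5 | (±)-2-{4-[(E)-3-(tert-butyldimethylsilyloxy)prop-1-en-1-yl]-2,6-dimethoxyphenoxy}propanoic acid | OC(=O)C(C)Oc1c(OC)cc(/C=C/CO[Si](C)(C)C(C)(C)C)cc1OC | intermediate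
6 | N-hydroxyphthalimide | ON1C(=O)c2ccccc2C1=O | starting material
7 | 1,3-dioxoisoindolin-2-yl (±)-2-{4-[(E)-3-(tert-butyldimethylsilyloxy)prop-1-en-1-yl]-2,6-dimethoxyphenoxy}propanoate | CC(Oc1c(OC)cc(/C=C/CO[Si](C)(C)C(C)(C)C)cc1OC)C(=O)ON1C(=O)c2ccccc2C1=O | intermediate
8 | 3,4,5-trimethoxybenzoyl chloride | COc1cc(C(Cl)=O)cc(OC)c1OC | starting material
9 | (R)-2-{4-[(E)-3-(tert-butyldimethylsilyloxy)prop-1-en-1-yl]-2,6-dimethoxyphenoxy}-1-(3,4,5-trimethoxyphenyl)propan-1-one | COc1cc(C(=O)[C@@H](C)Oc2c(OC)cc(/C=C/CO[Si](C)(C)C(C)(C)C)cc2OC)cc(OC)c1OC | intermediate
10 | (R)-2-{4-[(E)-3-hydroxyprop-1-en-1-yl]-2,6-dimethoxyphenoxy}-1-(3,4,5-trimethoxyphenyl)propan-1-one | COc1cc(C(=O)[C@@H](C)Oc2c(OC)cc(/C=C/CO)cc2OC)cc(OC)c1OC | target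

## Step count and least certain steps

Total step count: 5. Longest linear sequence: 5 (1 to 4 to 5 to 7 to 9 to 10). Compounds 2, 6 and 8 are bought.

**Step 4 (key step, proposed new method).** Three processes may go wrong:
- Facial discrimination in the bond-forming reductive elimination may be insufficient, because an α-aryloxy radical is more nucleophilic and less delocalised than the benzylic radicals of the precedents.
- Material may be lost through radical dimerisation or hydrogen abstraction, β-hydride elimination towards C9, or decarbonylation of the aroyl nickel complex.
- Zinc-assisted enolisation of the product may slowly erode the configuration at C8.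

The fallback uses known chiral-pool chemistry, sets out from 1 and comes back at 9. Phenol 1 is alkylated with commercial ethyl (S)-2-(tosyloxy)propanoate (K2CO3, MeCN, 50 °C). The SN2 reaction proceeds with inversion and gives ethyl (R)-2-{4-[(E)-3-hydroxyprop-1-en-1-yl]-2,6-dimethoxyphenoxy}propanoate F1. Silylation (TBSCl, imidazole, CH2Cl2) gives ethyl (R)-2-{4-[(E)-3-(tert-butyldimethylsilyloxy)prop-1-en-1-yl]-2,6-dimethoxyphenoxy}propanoate F2. Aminolysis with MeNH(OMe)·HCl and i-PrMgCl in THF at −20 °C gives (R)-2-{4-[(E)-3-(tert-butyldimethylsilyloxy)prop-1-en-1-yl]-2,6-dimethoxyphenoxy}-N-methoxy-N-methylpropanamide F3. A Weinreb ketone synthesis with commercial 3,4,5-trimethoxyphenylmagnesium bromide (THF, −20 to 0 °C, cold acidic quench) then gives 9. The chelated tetrahedral adduct shields C8–H until the quench. This sequence also supplies authentic (R)-9 for the configurational correlation named in assumption 1.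

**Step 5.** Two processes may go wrong: erosion of the C8 configuration if the fluoride medium turns basic during reaction or work-up, and acid-promoted ionisation of the C9'–O bond of the electron-rich cinnamyl system.

The fallback moves the deprotection ahead of the creation of the stereocentre, sets out from 7 and comes back at 10. The racemic ester 7 is desilylated with HF·pyridine to 1,3-dioxoisoindolin-2-yl (±)-2-{4-[(E)-3-hydroxyprop-1-en-1-yl]-2,6-dimethoxyphenoxy}propanoate F4. Acid chloride 8 is converted with pyridine-2-thiol and Et3N in CH2Cl2 into S-(pyridin-2-yl) 3,4,5-trimethoxybenzenecarbothioate F5. This acyl donor does not esterify a primary alcohol at 0 °C without activation. The coupling of step 4 is then run on F4 and F5, so 10 is formed in the last operation and nothing follows the setting of C8.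

**Step 1.** Three processes may go wrong: air oxidation and radical coupling of the electron-rich phenoxide of 1, loss of hydroxide from the phenoxide towards an extended quinone methide on warming, and elimination of HBr from 2 in competition with the hindered substitution.

The fallback builds the side chain after the ether bond, sets out from 2 and comes back at 3. Robust commercial syringaldehyde is alkylated with 2 (K2CO3, DMF, 60 °C) to methyl (±)-2-(4-formyl-2,6-dimethoxyphenoxy)propanoate F6. A Wittig reaction with (triphenylphosphoranylidene)acetaldehyde in toluene at 80 °C gives methyl (±)-2-{2,6-dimethoxy-4-[(E)-3-oxoprop-1-en-1-yl]phenoxy}propanoate F7. A Luche reduction (NaBH4, CeCl3·7H2O, MeOH, 0 °C) reduces the enal in the 1,2 sense beside the untouched methyl ester and gives 3. Compound 3 is silylated to 4 as in the second half of step 1.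

## Further compounds

F1 | step 4 | ethyl (R)-2-{4-[(E)-3-hydroxyprop-1-en-1-yl]-2,6-dimethoxyphenoxy}propanoate | CCOC(=O)[C@@H](C)Oc1c(OC)cc(/C=C/CO)cc1OC
F2 | step 4 | ethyl (R)-2-{4-[(E)-3-(tert-butyldimethylsilyloxy)prop-1-en-1-yl]-2,6-dimethoxyphenoxy}propanoate | CCOC(=O)[C@@H](C)Oc1c(OC)cc(/C=C/CO[Si](C)(C)C(C)(C)C)cc1OC
F3 | step 4 | (R)-2-{4-[(E)-3-(tert-butyldimethylsilyloxy)prop-1-en-1-yl]-2,6-dimethoxyphenoxy}-N-methoxy-N-methylpropanamide | CON(C)C(=O)[C@@H](C)Oc1c(OC)cc(/C=C/CO[Si](C)(C)C(C)(C)C)cc1OC
F4 | step 5 | 1,3-dioxoisoindolin-2-yl (±)-2-{4-[(E)-3-hydroxyprop-1-en-1-yl]-2,6-dimethoxyphenoxy}propanoate | CC(Oc1c(OC)cc(/C=C/CO)cc1OC)C(=O)ON1C(=O)c2ccccc2C1=O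
F5 | step 5 | S-(pyridin-2-yl) 3,4,5-trimethoxybenzenecarbothioate | COc1cc(C(=O)Sc2ccccn2)cc(OC)c1OC
F6 | step 1 | methyl (±)-2-(4-formyl-2,6-dimethoxyphenoxy)propanoate | COC(=O)C(C)Oc1c(OC)cc(C=O)cc1OC
F7 | step 1 | methyl (±)-2-{2,6-dimethoxy-4-[(E)-3-oxoprop-1-en-1-yl]phenoxy}propanoate | COC(=O)C(C)Oc1c(OC)cc(/C=C/C=O)cc1OC
A1 | alternative 1 | 2-bromo-1-(3,4,5-trimethoxyphenyl)propan-1-one (racemic) | CC(Br)C(=O)c1cc(OC)c(OC)c(OC)c1
A2 | alternative 1 | 2-diazo-1-(3,4,5-trimethoxyphenyl)propan-1-one | CC(=[N+]=[N-])C(=O)c1cc(OC)c(OC)c(OC)c1
A3 | alternative 2 | (R)-2-hydroxy-1-(3,4,5-trimethoxyphenyl)propan-1-one | COc1cc(C(=O)[C@@H](C)O)cc(OC)c1OC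
A4 | alternative 2 | (R)-3,5-dimethoxy-4-{[1-oxo-1-(3,4,5-trimethoxyphenyl)propan-2-yl]oxy}benzaldehyde | COc1cc(C(=O)[C@@H](C)Oc2c(OC)cc(C=O)cc2OC)cc(OC)c1OC
A5 | alternative 3 | (±)-2-{4-[(E)-3-(tert-butyldimethylsilyloxy)prop-1-en-1-yl]-2,6-dimethoxyphenoxy}-1-(3,4,5-trimethoxyphenyl)propan-1-one | COc1cc(C(=O)C(C)Oc2c(OC)cc(/C=C/CO[Si](C)(C)C(C)(C)C)cc2OC)cc(OC)c1OC
A6 | alternative 3 | (1S,2R)-2-{4-[(E)-3-(tert-butyldimethylsilyloxy)prop-1-en-1-yl]-2,6-dimethoxyphenoxy}-1-(3,4,5-trimethoxyphenyl)propan-1-ol | COc1cc([C@H](O)[C@@H](C)Oc2c(OC)cc(/C=C/CO[Si](C)(C)C(C)(C)C)cc2OC)cc(OC)c1OC
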